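**Plan**

Ring numbering used throughout: C1 (OAc), C2H=C3 (carries the exocyclic C7H2OBz), C4 (OH), C5 (OBz), C6 (OH).
Retrosynthesis: first the C4–H bond (hydride to a C4 ketone), then C3–C7 (enone α-carbon plus formaldehyde), then C1–O and C4=O (singlet oxygen across a 1,3-diene); this leaves the cis-dihydrodiol of bromobenzene, whose two hydroxyls are told apart as silyl ether (C6) and benzoate (C5).
Enabling feature: the C2=C3 double bond lies next to the C4 carbinol, so at the ketone level C2=C3–C4=O is a cyclohex-2-enone with C3 as its α-carbon, which a Lewis base turns into a nucleophile. The C4 carbonyl is the helper: the bromine of the diol brings it in and the last reduction takes it out.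
Forward: no ring is built (the six-membered ring is that of bromobenzene); oxygen is placed on C1 and C4, the one-carbon unit is joined at C3, and C4 is reduced last.
Stereochemistry: C5 and C6 come from the enzymatic cis-dihydroxylation (chiral pool), C1 from anti addition of singlet oxygen, C4 from hydride delivery directed by the free C6 hydroxyl.

Key step: step 5

Assumption: (1S,2S)-3-bromocyclohexa-3,5-diene-1,2-diol, the dioxygenase cis-dihydrodiol of bromobenzene, is taken as a commercial starting material.

**Route**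

Step 1
Reactants: 1 (1S,2S)-3-bromocyclohexa-3,5-diene-1,2-diol; 2 thexyldimethylsilyl chloride
Product: 3 (1S,6S)-2-bromo-6-[(thexyldimethylsilyl)oxy]cyclohexa-2,4-dien-1-ol
Conditions: TDSCl (1.05 equiv), imidazole, DMF, −10 → 0 °C
Reagents that add atoms: thexyldimethylsilyl chloride, CC(C)C(C)(C)[Si](C)(C)Cl
Why: Regioselective monosilylation with a bulky silyl chloride and imidazole should take the hydroxyl remote from bromine, the less hindered of the two; no stereocenter is touched.

Step 2
Reactants: 3 (1S,6S)-2-bromo-6-[(thexyldimethylsilyl)oxy]cyclohexa-2,4-dien-1-ol; 4 benzoyl chloride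
Product: 5 (1S,6S)-2-bromo-6-[(thexyldimethylsilyl)oxy]cyclohexa-2,4-dien-1-yl benzoate
Conditions: BzCl, pyridine, DMAP (cat.), CH2Cl2, 0 °C
Reagents that add atoms: benzoyl chloride, O=C(Cl)c1ccccc1
Why: DMAP-catalysed O-acylation of the one remaining hydroxyl, next to the C–Br carbon, places the future C5 benzoate; the cold, weakly basic medium should avoid silyl migration and aromatisation of the diene.

Step 3
Reactants: 5 (1S,6S)-2-bromo-6-[(thexyldimethylsilyl)oxy]cyclohexa-2,4-dien-1-yl benzoate; 6 dioxygen
Product: 8 (1S,5R,6S)-5-hydroxy-2-oxo-6-[(thexyldimethylsilyl)oxy]cyclohex-3-en-1-yl benzoate, via bromo endoperoxide 7 (not isolated)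
Conditions: O2, tetraphenylporphyrin (cat.), hν, CH2Cl2, −20 °C; then thiourea, MeOH (5% H2O), 0 °C → rt
Reagents that add atoms: dioxygen (as singlet oxygen), O=O
Why: Photosensitised [4+2] cycloaddition of singlet oxygen to the cyclic 1,3-diene should occur on the face anti to the cis benzoate and silyl ether, which sets the C1 oxygen trans to the C6 oxygen; thiourea then reduces the O–O bond and the geminal bromohydrin at C4 collapses to the ketone with loss of HBr, so the bromine decides which end becomes the carbonyl.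

Step 4
Reactants: 8 (1S,5R,6S)-5-hydroxy-2-oxo-6-[(thexyldimethylsilyl)oxy]cyclohex-3-en-1-yl benzoate; 9 acetic anhydride
Product: 10 (1S,5R,6S)-5-acetoxy-2-oxo-6-[(thexyldimethylsilyl)oxy]cyclohex-3-en-1-yl benzoate
Conditions: Ac2O, pyridine, DMAP (cat.), CH2Cl2, 0 °C
Reagents that add atoms: acetic anhydride, CC(=O)OC(C)=O
Why: Standard acetylation of the only free hydroxyl installs the C1 acetate of the target with retention at C1.

Step 5
Reactants: 10 (1S,5R,6S)-5-acetoxy-2-oxo-6-[(thexyldimethylsilyl)oxy]cyclohex-3-en-1-yl benzoate; 11 formaldehyde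
Product: 12 (1S,5R,6S)-5-acetoxy-3-(hydroxymethyl)-2-oxo-6-[(thexyldimethylsilyl)oxy]cyclohex-3-en-1-yl benzoate
Conditions: 37% aq. HCHO (3 equiv), DMAP (0.3 equiv), THF–H2O, 0 °C → rt
Reagents that add atoms: formaldehyde, C=O
Why: Morita–Baylis–Hillman reaction: DMAP adds reversibly to the β-carbon C2 of the enone C2=C3–C4=O, the ammonium enolate attacks formaldehyde through C3 to form the C3–C7 bond, and proton transfer with E1cB loss of DMAP restores the C2=C3 double bond. The closest known reaction type is the amine-catalysed α-hydroxymethylation of cyclohex-2-enones with aqueous formaldehyde, which is established for 4,5,6-trioxygenated cyclohexenones of the carbasugar series. No ring is closed and no stereocenter is created, so the step only has to leave C1, C5 and C6 as they are. Regioselectivity is inherent, because C3 is the only enone α-carbon and its position was fixed when the bromine-bearing carbon became the C4 carbonyl. The selectivity that is needed is chemoselectivity against epimerisation at C5, β-elimination of the C6 oxygen and ester cleavage; a nucleophilic, weakly basic catalyst at or below room temperature and the bulky silyl ether on C6 should secure it.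

Step 6
Reactants: 12 (1S,5R,6S)-5-acetoxy-3-(hydroxymethyl)-2-oxo-6-[(thexyldimethylsilyl)oxy]cyclohex-3-en-1-yl benzoate; 4 benzoyl chloride
Product: 13 [(3R,4S,5S)-3-acetoxy-5-(benzoyloxy)-6-oxo-4-[(thexyldimethylsilyl)oxy]cyclohex-1-en-1-yl]methyl benzoate
Conditions: BzCl, pyridine, CH2Cl2, 0 °C
Reagents that add atoms: benzoyl chloride, O=C(Cl)c1ccccc1
Why: O-Benzoylation of the primary allylic alcohol, the only free hydroxyl, gives the C7 benzoate without any selectivity problem.

Step 7
Reactants: 13 [(3R,4S,5S)-3-acetoxy-5-(benzoyloxy)-6-oxo-4-[(thexyldimethylsilyl)oxy]cyclohex-1-en-1-yl]methyl benzoate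
Product: 14 [(3R,4S,5S)-3-acetoxy-5-(benzoyloxy)-4-hydroxy-6-oxocyclohex-1-en-1-yl]methyl benzoate
Conditions: HF·pyridine, THF–pyridine, 0 °C → rt
Reagents that add atoms: none
Why: Fluoride-mediated desilylation in a buffered acidic medium frees the C6 hydroxyl; the absence of base should prevent benzoyl migration from C5 to C6 and β-elimination of the new β-hydroxy ketone.

Step 8
Reactants: 14 [(3R,4S,5S)-3-acetoxy-5-(benzoyloxy)-4-hydroxy-6-oxocyclohex-1-en-1-yl]methyl benzoate
Product: 15 [(3R,4S,5R,6S)-3-acetoxy-5-(benzoyloxy)-4,6-dihydroxycyclohex-1-en-1-yl]methyl benzoate (CNP0169028.1)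
Conditions: Me4NBH(OAc)3 (5 equiv), MeCN–AcOH (1:1), −30 → −20 °C; aq. Rochelle salt/NaHCO3 work-up
Reagents that add atoms: none
Why: Evans–Saksena hydroxyl-directed reduction: the C6 hydroxyl exchanges onto boron and delivers hydride intramolecularly to the C4 carbonyl on its own face, so the new C4 hydroxyl should come out anti to C6–OH and trans to the C5 benzoate; the reagent reduces only the bound ketone in 1,2-fashion and leaves the esters alone.

**Compound list**

1 | (1S,2S)-3-bromocyclohexa-3,5-diene-1,2-diol | O[C@H]1C=CC=C(Br)[C@H]1O | starting material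
2 | thexyldimethylsilyl chloride, chloro(dimethyl)(2,3-dimethylbutan-2-yl)silane | CC(C)C(C)(C)[Si](C)(C)Cl | starting material
3 | (1S,6S)-2-bromo-6-[(thexyldimethylsilyl)oxy]cyclohexa-2,4-dien-1-ol (silyl ether on the hydroxyl remote from Br, cis to the free OH) | CC(C)C(C)(C)[Si](C)(C)O[C@H]1C=CC=C(Br)[C@H]1O | intermediate
4 | benzoyl chloride | O=C(Cl)c1ccccc1 | starting material
5 | (1S,6S)-2-bromo-6-[(thexyldimethylsilyl)oxy]cyclohexa-2,4-dien-1-yl benzoate | CC(C)C(C)(C)[Si](C)(C)O[C@H]1C=CC=C(Br)[C@H]1OC(=O)c1ccccc1 | intermediate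
6 | dioxygen | O=O | starting material
7 | bromo endoperoxide: 1-bromo-8-[(thexyldimethylsilyl)oxy]-2,3-dioxabicyclo[2.2.2]oct-5-en-7-yl benzoate, O–O bridge anti to the benzoate and the silyl ether | O1O[C@@H]2C=C[C@@]1(Br)[C@@H](OC(=O)c3ccccc3)[C@H]2O[Si](C)(C)C(C)(C)C(C)C | intermediate
8 | (1S,5R,6S)-5-hydroxy-2-oxo-6-[(thexyldimethylsilyl)oxy]cyclohex-3-en-1-yl benzoate | O[C@@H]1C=CC(=O)[C@@H](OC(=O)c2ccccc2)[C@H]1O[Si](C)(C)C(C)(C)C(C)C | intermediate
9 | acetic anhydride | CC(=O)OC(C)=O | starting material
10 | (1S,5R,6S)-5-acetoxy-2-oxo-6-[(thexyldimethylsilyl)oxy]cyclohex-3-en-1-yl benzoate | CC(=O)O[C@@H]1C=CC(=O)[C@@H](OC(=O)c2ccccc2)[C@H]1O[Si](C)(C)C(C)(C)C(C)C | intermediate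
11 | formaldehyde | C=O | starting material
12 | (1S,5R,6S)-5-acetoxy-3-(hydroxymethyl)-2-oxo-6-[(thexyldimethylsilyl)oxy]cyclohex-3-en-1-yl benzoate | CC(=O)O[C@@H]1C=C(CO)C(=O)[C@@H](OC(=O)c2ccccc2)[C@H]1O[Si](C)(C)C(C)(C)C(C)C | intermediate
13 | [(3R,4S,5S)-3-acetoxy-5-(benzoyloxy)-6-oxo-4-[(thexyldimethylsilyl)oxy]cyclohex-1-en-1-yl]methyl benzoate | CC(=O)O[C@@H]1C=C(COC(=O)c2ccccc2)C(=O)[C@@H](OC(=O)c2ccccc2)[C@H]1O[Si](C)(C)C(C)(C)C(C)C | intermediate
14 | [(3R,4S,5S)-3-acetoxy-5-(benzoyloxy)-4-hydroxy-6-oxocyclohex-1-en-1-yl]methyl benzoate | CC(=O)O[C@@H]1C=C(COC(=O)c2ccccc2)C(=O)[C@@H](OC(=O)c2ccccc2)[C@H]1O | intermediate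
15 | [(3R,4S,5R,6S)-3-acetoxy-5-(benzoyloxy)-4,6-dihydroxycyclohex-1-en-1-yl]methyl benzoate | CC(=O)O[C@@H]1C=C(COC(=O)c2ccccc2)[C@H](O)[C@@H](OC(=O)c2ccccc2)[C@H]1O | target

**Count and risks**

Total step count: 8. Longest linear sequence: 8 steps, from 1 to 15.

Steps most likely to fail:

Step 5. Under amine and water the ketone may enolise towards C5 and epimerise the benzoate-bearing carbon, or the aldol may stall on the hindered γ-acetoxy enone. The fallback replaces the aldol by a cross-coupling and sets out from 10. Iodination at C3 with iodine and pyridine in CH2Cl2 should give (1S,5R,6S)-5-acetoxy-3-iodo-2-oxo-6-[(thexyldimethylsilyl)oxy]cyclohex-3-en-1-yl benzoate F1. A Stille coupling of this vinyl iodide with (tributylstannyl)methanol (Pd2(dba)3, AsPh3, CuI, NMP, 50 °C) should then give 12, where the fallback comes back to the route.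

Step 8. Hydride delivery may lose its facial bias if the ring prefers the conformer with the C6 hydroxyl equatorial and out of reach of the carbonyl, or the borohydride may fail to bind the hindered hydroxyl. The fallback uses an undirected reduction followed by inversion and sets out from 13. Luche reduction (NaBH4, CeCl3·7H2O, MeOH, −78 °C), with hydride expected anti to the C5 and C6 substituents, should give the C4-epimeric allylic alcohol F2. Mitsunobu inversion with chloroacetic acid (PPh3, DIAD, toluene, 0 °C) should give the C4 chloroacetate F3 with the configuration of the target; the cis benzoate on C5 cannot take part. Thiourea with NaHCO3 in EtOH removes the chloroacetyl group in the presence of acetate and benzoates and gives the C6 silyl ether of the target F4. HF·pyridine then gives 15, where the fallback comes back to the route.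

Step 1. The silyl chloride may discriminate poorly between the two allylic hydroxyls, or the silyl group may migrate between the cis oxygens. The fallback differentiates by selective deacylation and sets out from 1. Benzoylation of both hydroxyls (BzCl, pyridine, DMAP) gives (1S,2S)-3-bromocyclohexa-3,5-diene-1,2-diyl dibenzoate F5. Lipase-mediated hydrolysis (Candida rugosa lipase, phosphate buffer pH 7, acetone) should cleave the more accessible ester remote from bromine and give (1S,6S)-2-bromo-6-hydroxycyclohexa-2,4-dien-1-yl benzoate F6. Silylation of the single free hydroxyl with TDSCl and imidazole gives 5, where the fallback comes back to the route.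

**Further compounds**

F1 | step 5 | (1S,5R,6S)-5-acetoxy-3-iodo-2-oxo-6-[(thexyldimethylsilyl)oxy]cyclohex-3-en-1-yl benzoate | CC(=O)O[C@@H]1C=C(I)C(=O)[C@@H](OC(=O)c2ccccc2)[C@H]1O[Si](C)(C)C(C)(C)C(C)C
F2 | step 8 | C4 epimer of the silyl-protected target: [(3R,4S,5R,6R)-3-acetoxy-5-(benzoyloxy)-6-hydroxy-4-[(thexyldimethylsilyl)oxy]cyclohex-1-en-1-yl]methyl benzoate, C4–OH cis to the C5 benzoate | CC(=O)O[C@@H]1C=C(COC(=O)c2ccccc2)[C@@H](O)[C@@H](OC(=O)c2ccccc2)[C@H]1O[Si](C)(C)C(C)(C)C(C)C
F3 | step 8 | C4 chloroacetate of the C6 silyl ether of the target, chloroacetoxy group trans to the C5 benzoate | CC(=O)O[C@@H]1C=C(COC(=O)c2ccccc2)[C@H](OC(=O)CCl)[C@@H](OC(=O)c2ccccc2)[C@H]1O[Si](C)(C)C(C)(C)C(C)C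
F4 | step 8 | C6 thexyldimethylsilyl ether of the target | CC(=O)O[C@@H]1C=C(COC(=O)c2ccccc2)[C@H](O)[C@@H](OC(=O)c2ccccc2)[C@H]1O[Si](C)(C)C(C)(C)C(C)C
F5 | step 1 | (1S,2S)-3-bromocyclohexa-3,5-diene-1,2-diyl dibenzoate | O=C(O[C@H]1C=CC=C(Br)[C@H]1OC(=O)c1ccccc1)c1ccccc1
F6 | step 1 | (1S,6S)-2-bromo-6-hydroxycyclohexa-2,4-dien-1-yl benzoate | O[C@H]1C=CC=C(Br)[C@H]1OC(=O)c1ccccc1
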